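**Retrosynthetic overview**
- The route rests on ring B of the flavanone, a 1,3,4-trisubstituted benzene: C1' sits on flavanone C2, C3' on flavone C8, and C4' carries the hydroxyl. This ring is built last.
- Ring B is cut at C2'–C3' and C4'–C5': a cobalt-catalysed [4+2] joins a buta-1,3-dien-2-yl group on the configured C2 with an alkynyl pinacol boronate on flavone C8. DDQ then aromatises the ring and the boron becomes the C4' oxygen.
- Diene half: the pyranone ring C of a chromone is closed from an acetophenone, copper-catalysed asymmetric conjugate alkynylation sets C2 (S), and ethene enyne metathesis gives the diene.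
- Alkyne half: apigenin (rings A, C and B of the flavone bought intact) is benzylated, iodinated at C8, coupled by Sonogashira reaction, desilylated and borylated.
- Ring order: chromone ring C, then ring B by cycloaddition; one hydrogenolysis unmasks all phenols.

Key step: step 11

Remark: every masked phenol carries a benzyl ether, because the chromone half meets aqueous HCl and a silyl triflate that acetal groups would not survive. Which StackPhos antipode gives the 2S product in step 3 is fixed by a test run, both antipodes being available. Compound 1 is taken as purchased.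

**Step 1**
Reactants: 1 1-(2,6-dihydroxy-4-methoxyphenyl)ethan-1-one; 2 benzyl bromide
Product: 3 1-[2-(benzyloxy)-6-hydroxy-4-methoxyphenyl]ethan-1-one
Conditions: BnBr (1.05 equiv), K2CO3 (1.1 equiv), acetone, reflux
Reagents that add atoms: benzyl bromide, BrCc1ccccc1
Why: Williamson etherification of the symmetrical diphenol should stop after one alkylation, because the remaining hydroxyl is held in a hydrogen bond to the acetyl carbonyl and is far less nucleophilic.

**Step 2**
Reactants: 3 1-[2-(benzyloxy)-6-hydroxy-4-methoxyphenyl]ethan-1-one; 4 N,N-dimethylformamide dimethyl acetal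
Product: 6 5-(benzyloxy)-7-methoxy-4H-chromen-4-one, via enaminone 5 (not isolated)
Conditions: Me2NCH(OMe)2 (3 equiv), toluene, 100 °C; evaporate; conc. aq. HCl, CH2Cl2, rt
Reagents that add atoms: N,N-dimethylformamide dimethyl acetal, COC(OC)N(C)C
Why: Enaminone route to chromones: the methyl ketone condenses with the amide acetal, then acid-promoted addition of the ortho phenol to the enaminone and loss of dimethylamine closes the pyranone ring, while the benzyl ether withstands brief HCl at room temperature.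

**Step 3**
Reactants: 6 5-(benzyloxy)-7-methoxy-4H-chromen-4-one; 7 (triisopropylsilyl)acetylene
Product: 10 (S)-5-(benzyloxy)-7-methoxy-2-[(triisopropylsilyl)ethynyl]chroman-4-one, via benzopyrylium triflate 8 (not isolated), via silyl enol ether 9 (not isolated)
Conditions: t-BuMe2SiOTf (1.3 equiv), i-Pr2NEt (1.6 equiv), CuI (5 mol %), StackPhos (6 mol %), toluene, −78 → −20 °C; then 1 M aq. HCl, THF, 0 °C
Reagents that add atoms: (triisopropylsilyl)acetylene, C#C[Si](C(C)C)(C(C)C)C(C)C
Why: Copper-catalysed enantioselective conjugate alkynylation of a chromone: the silyl triflate turns 6 into the 4-siloxybenzopyrylium ion, the copper acetylide bearing the chiral P,N ligand adds to C2 through the face the ligand leaves open and so sets the S centre, and acid work-up hydrolyses the silyl enol ether, the benzyl and methyl ethers being inert to the silyl triflate.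

**Step 4**
Reactants: 10 (S)-5-(benzyloxy)-7-methoxy-2-[(triisopropylsilyl)ethynyl]chroman-4-one
Product: 11 (S)-5-(benzyloxy)-2-ethynyl-7-methoxychroman-4-one
Conditions: Bu4NF (1.2 equiv), AcOH (1.3 equiv), THF, 0 °C → rt
Reagents that add atoms: none
Why: Fluoride-induced protodesilylation of the alkynyl C–Si bond, with the acetic acid buffer keeping the medium from enolising the ketone so that retro-oxa-Michael ring opening, which would erode C2, is avoided.

**Step 5**
Reactants: 11 (S)-5-(benzyloxy)-2-ethynyl-7-methoxychroman-4-one; 12 ethene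
Product: 13 (S)-5-(benzyloxy)-2-(buta-1,3-dien-2-yl)-7-methoxychroman-4-one
Conditions: ethene (1 atm), second-generation Grubbs catalyst (5 mol %), CH2Cl2, rt → 40 °C
Reagents that add atoms: ethene, C=C
Why: Ene–yne cross-metathesis of a terminal alkyne with ethene: the ruthenium methylidene adds across the alkyne, the ruthenacyclobutene opens to a vinylcarbene and ethene releases the 2-substituted buta-1,3-diene, a process that works well with propargylic oxygen substituents and breaks no bond at C2.

**Step 6**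
Reactants: 14 apigenin; 2 benzyl bromide
Product: 15 5,7-bis(benzyloxy)-2-[4-(benzyloxy)phenyl]-4H-chromen-4-one
Conditions: BnBr (3.6 equiv), K2CO3 (4 equiv), Bu4NI (cat.), DMF, 80 °C
Reagents that add atoms: benzyl bromide, BrCc1ccccc1
Why: Threefold Williamson etherification, in which heat, excess halide and iodide catalysis carry the hydrogen-bonded 5-OH to completion.

**Step 7**
Reactants: 15 5,7-bis(benzyloxy)-2-[4-(benzyloxy)phenyl]-4H-chromen-4-one; 16 N-iodosuccinimide
Product: 17 5,7-bis(benzyloxy)-2-[4-(benzyloxy)phenyl]-8-iodo-4H-chromen-4-one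
Conditions: NIS (1.05 equiv), CF3CO2H (0.1 equiv), CH2Cl2–MeCN, 0 °C → rt, dark
Reagents that add atoms: N-iodosuccinimide, O=C1CCC(=O)N1I
Why: Electrophilic aromatic iodination of the phloroglucinol-type ring A, where fully O-alkylated 5,7-dioxygenated flavones react at C8 (between O1 and one benzyloxy group, para to the 5-benzyloxy group) rather than at C6 (wedged between two benzyloxy groups), the acid being kept catalytic so that the 5-O-benzyl group, whose loss would redirect attack to C6, stays on.

**Step 8**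
Reactants: 17 5,7-bis(benzyloxy)-2-[4-(benzyloxy)phenyl]-8-iodo-4H-chromen-4-one; 7 (triisopropylsilyl)acetylene
Product: 18 5,7-bis(benzyloxy)-2-[4-(benzyloxy)phenyl]-8-[(triisopropylsilyl)ethynyl]-4H-chromen-4-one
Conditions: PdCl2(PPh3)2 (5 mol %), CuI (10 mol %), Et3N–DMF, 60 °C
Reagents that add atoms: (triisopropylsilyl)acetylene, C#C[Si](C(C)C)(C(C)C)C(C)C
Why: Sonogashira coupling, in which the slim copper acetylide is little affected by the two ortho oxygen substituents flanking C8.

**Step 9**
Reactants: 18 5,7-bis(benzyloxy)-2-[4-(benzyloxy)phenyl]-8-[(triisopropylsilyl)ethynyl]-4H-chromen-4-one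
Product: 19 5,7-bis(benzyloxy)-2-[4-(benzyloxy)phenyl]-8-ethynyl-4H-chromen-4-one
Conditions: Bu4NF (1.2 equiv), AcOH (1.3 equiv), THF, 0 °C → rt
Reagents that add atoms: none
Why: Fluoride-induced protodesilylation of the arylalkynyl C–Si bond, to which the flavone and the benzyl ethers are inert.

**Step 10**
Reactants: 19 5,7-bis(benzyloxy)-2-[4-(benzyloxy)phenyl]-8-ethynyl-4H-chromen-4-one; 20 2-isopropoxy-4,4,5,5-tetramethyl-1,3,2-dioxaborolane
Product: 23 5,7-bis(benzyloxy)-2-[4-(benzyloxy)phenyl]-8-[(4,4,5,5-tetramethyl-1,3,2-dioxaborolan-2-yl)ethynyl]-4H-chromen-4-one, via lithium acetylide 21 (not isolated), via lithium borate 22 (not isolated)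
Conditions: LiN(SiMe3)2 (1.05 equiv), THF, −78 °C; i-PrOBpin (1.2 equiv), −78 °C; HCl in Et2O (1.1 equiv), −78 °C → rt; filter under argon, evaporate
Reagents that add atoms: 2-isopropoxy-4,4,5,5-tetramethyl-1,3,2-dioxaborolane, CC(C)OB1OC(C)(C)C(C)(C)O1
Why: Alkynylboronate synthesis by acetylide borylation: the hindered amide base removes only the alkyne proton, the most acidic one, without adding to the flavone carbonyl, the acetylide adds to boron and anhydrous HCl expels isopropanol from the borate, so the moisture-sensitive ester is obtained without aqueous work-up.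

**Step 11**
Reactants: 13 (S)-5-(benzyloxy)-2-(buta-1,3-dien-2-yl)-7-methoxychroman-4-one; 23 5,7-bis(benzyloxy)-2-[4-(benzyloxy)phenyl]-8-[(4,4,5,5-tetramethyl-1,3,2-dioxaborolan-2-yl)ethynyl]-4H-chromen-4-one
Product: 24 (2S)-5-(benzyloxy)-7-methoxychroman-4-one whose ring B is a cyclohexa-1,4-diene (C1'=C6' and C3'=C4') with the pinacolboryl group on C4' and C8 of tri-O-benzylapigenin on C3'
Conditions: CoBr2(dppe) (10 mol %), Zn powder (20 mol %), ZnI2 (20 mol %), CH2Cl2, rt, 13 (1.3 equiv) added slowly
Reagents that add atoms: none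
Why: Zinc reduces CoBr2(dppe) to a monovalent cobalt complex that ZnI2 renders cationic; this binds the s-cis diene of 13 and the alkyne of 23, couples them oxidatively to an allyl–cobalt–vinyl metallacycle and releases the 1,4-cyclohexadiene by reductive elimination, forming C2'–C3' and C4'–C5'. The closest known reaction type is the cobalt-catalysed Diels–Alder reaction of alkynyl pinacol boronates with 2-substituted 1,3-dienes, which runs at room temperature where the thermal cycloaddition of these unactivated partners would not. Ring B closes in an intermolecular [4+2] mode, four carbons coming from the diene on C2 and two from the alkyne on C8. No stereocentre is created, and C2 should keep its S configuration because the medium is neither basic nor protic and no bond to C2 is broken. The selectivity needed is regiochemical (boron on C4', para to C1', and the flavone on C3'): the boron-polarised alkyne is expected to offer its flavonyl-bearing carbon to the more electron-rich diene terminus C2' next to the substituted carbon, dppe is the ligand expected to favour this para pairing, and the ligand on cobalt can be exchanged if the other isomer prevails. Cross-selectivity over diene dimerisation and alkyne trimerisation is helped by the slight excess and slow addition of 13.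

**Step 12**
Reactants: 24 the cyclohexa-1,4-dienyl boronate
Product: 25 (2S)-5-(benzyloxy)-7-methoxy-2-{3-[5,7-bis(benzyloxy)-2-(4-benzyloxyphenyl)-4-oxo-4H-chromen-8-yl]-4-(4,4,5,5-tetramethyl-1,3,2-dioxaborolan-2-yl)phenyl}chroman-4-one
Conditions: DDQ (1.1 equiv), toluene, rt
Reagents that add atoms: none
Why: Dehydrogenative aromatisation of a 1,4-cyclohexadiene by DDQ (hydride abstraction from a doubly allylic CH2, then proton loss), which at room temperature should be much faster than oxidation at the C2–H of the chromanone or at the benzyl ethers and leaves the C–B bond intact.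

**Step 13**
Reactants: 25 the arylboronate; 26 trimethylamine N-oxide
Product: 28 (2S)-5-(benzyloxy)-2-{3-[5,7-bis(benzyloxy)-2-(4-benzyloxyphenyl)-4-oxo-4H-chromen-8-yl]-4-hydroxyphenyl}-7-methoxychroman-4-one, via aryl borate 27 (not isolated)
Conditions: Me3NO (3 equiv), THF, rt → 40 °C; aq. NH4Cl
Reagents that add atoms: trimethylamine N-oxide, C[N+](C)(C)[O-]
Why: Ipso-hydroxylation of an arylboronate by an amine N-oxide: the oxide oxygen adds to boron, the aryl group migrates from boron to oxygen with loss of trimethylamine and the borate is hydrolysed on work-up, so neither peroxide nor hydroxide meets the flavone enone or the base-sensitive C2 centre.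

**Step 14**
Reactants: 28 the tetra-O-benzyl biflavonoid
Product: 29 (2S)-2-{3-[5,7-dihydroxy-2-(4-hydroxyphenyl)-4-oxo-4H-chromen-8-yl]-4-hydroxyphenyl}-5-hydroxy-7-methoxychroman-4-one (target)
Conditions: H2 (1 atm), Pd/C (10 %), THF–MeOH, rt
Reagents that add atoms: none
Why: Hydrogenolysis of the four aryl benzyl ethers under neutral conditions, where the flavone C2=C3 bond and the aryl ketones are reduced far more slowly and no base is present to open the flavanone and racemise C2.

**Compound list**
1 | 1-(2,6-dihydroxy-4-methoxyphenyl)ethan-1-one | CC(=O)c1c(O)cc(OC)cc1O | starting material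
2 | benzyl bromide | BrCc1ccccc1 | starting material
3 | 1-[2-(benzyloxy)-6-hydroxy-4-methoxyphenyl]ethan-1-one | CC(=O)c1c(O)cc(OC)cc1OCc1ccccc1 | intermediate
4 | N,N-dimethylformamide dimethyl acetal | COC(OC)N(C)C | starting material
5 | (E)-1-[2-(benzyloxy)-6-hydroxy-4-methoxyphenyl]-3-(dimethylamino)prop-2-en-1-one | CN(C)/C=C/C(=O)c1c(O)cc(OC)cc1OCc1ccccc1 | intermediate (not isolated)
6 | 5-(benzyloxy)-7-methoxy-4H-chromen-4-one | COc1cc(OCc2ccccc2)c2c(=O)ccoc2c1 | intermediate
7 | (triisopropylsilyl)acetylene | C#C[Si](C(C)C)(C(C)C)C(C)C | starting material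
8 | 5-(benzyloxy)-4-[(tert-butyldimethylsilyl)oxy]-7-methoxychromenylium trifluoromethanesulfonate | COc1cc(OCc2ccccc2)c2c(O[Si](C)(C)C(C)(C)C)cc[o+]c2c1.[O-]S(=O)(=O)C(F)(F)F | intermediate (not isolated)
9 | (S)-5-(benzyloxy)-4-[(tert-butyldimethylsilyl)oxy]-7-methoxy-2-[(triisopropylsilyl)ethynyl]-2H-chromene | COc1cc(OCc2ccccc2)c2c(c1)O[C@H](C#C[Si](C(C)C)(C(C)C)C(C)C)C=C2O[Si](C)(C)C(C)(C)C | intermediate (not isolated)
10 | (S)-5-(benzyloxy)-7-methoxy-2-[(triisopropylsilyl)ethynyl]chroman-4-one | COc1cc(OCc2ccccc2)c2c(c1)O[C@H](C#C[Si](C(C)C)(C(C)C)C(C)C)CC2=O | intermediate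
11 | (S)-5-(benzyloxy)-2-ethynyl-7-methoxychroman-4-one | COc1cc(OCc2ccccc2)c2c(c1)O[C@H](C#C)CC2=O | intermediate
12 | ethene | C=C | starting material
13 | (S)-5-(benzyloxy)-2-(buta-1,3-dien-2-yl)-7-methoxychroman-4-one | COc1cc(OCc2ccccc2)c2c(c1)O[C@H](C(=C)C=C)CC2=O | intermediate
14 | apigenin | O=c1cc(-c2ccc(O)cc2)oc2cc(O)cc(O)c12 | starting material
15 | 5,7-bis(benzyloxy)-2-[4-(benzyloxy)phenyl]-4H-chromen-4-one | O=c1cc(-c2ccc(OCc3ccccc3)cc2)oc2cc(OCc3ccccc3)cc(OCc3ccccc3)c12 | intermediate
16 | N-iodosuccinimide | O=C1CCC(=O)N1I | starting material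
17 | 5,7-bis(benzyloxy)-2-[4-(benzyloxy)phenyl]-8-iodo-4H-chromen-4-one | O=c1cc(-c2ccc(OCc3ccccc3)cc2)oc2c(I)c(OCc3ccccc3)cc(OCc3ccccc3)c12 | intermediate
18 | 5,7-bis(benzyloxy)-2-[4-(benzyloxy)phenyl]-8-[(triisopropylsilyl)ethynyl]-4H-chromen-4-one | O=c1cc(-c2ccc(OCc3ccccc3)cc2)oc2c(C#C[Si](C(C)C)(C(C)C)C(C)C)c(OCc3ccccc3)cc(OCc3ccccc3)c12 | intermediate
19 | 5,7-bis(benzyloxy)-2-[4-(benzyloxy)phenyl]-8-ethynyl-4H-chromen-4-one | O=c1cc(-c2ccc(OCc3ccccc3)cc2)oc2c(C#C)c(OCc3ccccc3)cc(OCc3ccccc3)c12 | intermediate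
20 | 2-isopropoxy-4,4,5,5-tetramethyl-1,3,2-dioxaborolane | CC(C)OB1OC(C)(C)C(C)(C)O1 | starting material
21 | lithium acetylide of 19 | [Li]C#Cc1c(OCc2ccccc2)cc(OCc2ccccc2)c2c(=O)cc(-c3ccc(OCc4ccccc4)cc3)oc12 | intermediate (not isolated)
22 | lithium alkynyl(isopropoxy)(pinacolato)borate from 21 and 20 | [Li+].CC(C)O[B-]1(C#Cc2c(OCc3ccccc3)cc(OCc3ccccc3)c3c(=O)cc(-c4ccc(OCc5ccccc5)cc4)oc23)OC(C)(C)C(C)(C)O1 | intermediate (not isolated)
23 | 5,7-bis(benzyloxy)-2-[4-(benzyloxy)phenyl]-8-[(4,4,5,5-tetramethyl-1,3,2-dioxaborolan-2-yl)ethynyl]-4H-chromen-4-one | CC1(C)OB(C#Cc2c(OCc3ccccc3)cc(OCc3ccccc3)c3c(=O)cc(-c4ccc(OCc5ccccc5)cc4)oc23)OC1(C)C | intermediate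
24 | (2S)-5-(benzyloxy)-7-methoxychroman-4-one with ring B as cyclohexa-1,4-diene, Bpin on C4', tri-O-benzylapigenin-8-yl on C3' | COc1cc(OCc2ccccc2)c2c(c1)O[C@H](C1=CCC(B3OC(C)(C)C(C)(C)O3)=C(c3c(OCc4ccccc4)cc(OCc4ccccc4)c4c(=O)cc(-c5ccc(OCc6ccccc6)cc5)oc34)C1)CC2=O | intermediate
25 | (2S)-5-(benzyloxy)-7-methoxy-2-{3-[5,7-bis(benzyloxy)-2-(4-benzyloxyphenyl)-4-oxo-4H-chromen-8-yl]-4-(pinacolboryl)phenyl}chroman-4-one | COc1cc(OCc2ccccc2)c2c(c1)O[C@H](c1ccc(B3OC(C)(C)C(C)(C)O3)c(-c3c(OCc4ccccc4)cc(OCc4ccccc4)c4c(=O)cc(-c5ccc(OCc6ccccc6)cc5)oc34)c1)CC2=O | intermediate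
26 | trimethylamine N-oxide | C[N+](C)(C)[O-] | starting material
27 | aryl pinacol borate (ArO–Bpin) formed from 25 | COc1cc(OCc2ccccc2)c2c(c1)O[C@H](c1ccc(OB3OC(C)(C)C(C)(C)O3)c(-c3c(OCc4ccccc4)cc(OCc4ccccc4)c4c(=O)cc(-c5ccc(OCc6ccccc6)cc5)oc34)c1)CC2=O | intermediate (not isolated)
28 | (2S)-5-(benzyloxy)-2-{3-[5,7-bis(benzyloxy)-2-(4-benzyloxyphenyl)-4-oxo-4H-chromen-8-yl]-4-hydroxyphenyl}-7-methoxychroman-4-one | COc1cc(OCc2ccccc2)c2c(c1)O[C@H](c1ccc(O)c(-c3c(OCc4ccccc4)cc(OCc4ccccc4)c4c(=O)cc(-c5ccc(OCc6ccccc6)cc5)oc34)c1)CC2=O | intermediate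
29 | (2S)-2-{3-[5,7-dihydroxy-2-(4-hydroxyphenyl)-4-oxo-4H-chromen-8-yl]-4-hydroxyphenyl}-5-hydroxy-7-methoxychroman-4-one | COc1cc(O)c2c(c1)O[C@H](c1ccc(O)c(-c3c(O)cc(O)c4c(=O)cc(-c5ccc(O)cc5)oc34)c1)CC2=O | target

**Step count and risks**
Total steps: 14. Longest linear sequence: 9 steps (steps 1–5 then 11–14, or steps 6–14).

Steps most likely to fail:

1. Step 11. The alkyne and diene termini may pair the other way, placing the flavone on C4' and boron on C3'. The cobalt catalyst may also fail to engage the doubly ortho-flanked alkyne, so that diene dimerisation takes over, or ZnI2 may ionise the allylic C2–O bond. Fallback: ring B is brought in as a finished arene and the C3'–C8 bond is made by Suzuki–Miyaura coupling. Setting out from chromone 6, conjugate addition of commercial [4-(benzyloxy)-3-chlorophenyl]boronic acid (OB(O)c1ccc(OCc2ccccc2)c(Cl)c1) catalysed by divalent palladium (Pd(OCOCF3)2, t-Bu-PyOx antipode chosen for 2S, NH4PF6, H2O, ClCH2CH2Cl, 60 °C) should give (S)-5-(benzyloxy)-2-[4-(benzyloxy)-3-chlorophenyl]-7-methoxychroman-4-one F1. In parallel, iodide 17 undergoes Miyaura borylation (B2pin2, PdCl2(dppf), KOAc, dioxane, 90 °C) to 5,7-bis(benzyloxy)-2-[4-(benzyloxy)phenyl]-8-(4,4,5,5-tetramethyl-1,3,2-dioxaborolan-2-yl)-4H-chromen-4-one F2. Coupling of F1 with F2 (Pd(OAc)2, SPhos, CsF, dioxane, 90 °C) should give the penta-O-benzyl biflavonoid F3, and hydrogenolysis under the conditions of step 14 rejoins the route at 29.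

2. Step 3. Facial discrimination may be poor, or addition sluggish, on the electron-rich 5,7-dialkoxybenzopyrylium ion. Fallback: resolution replaces asymmetric catalysis. Setting out from 6 and 7, the addition is run without chiral ligand (t-BuMe2SiOTf, i-Pr2NEt, CuI, CH2Cl2, 0 °C; then aq. HCl) through the racemic silyl enol ether F4 to racemic 5-(benzyloxy)-7-methoxy-2-[(triisopropylsilyl)ethynyl]chroman-4-one F5. Preparative chromatography on a chiral stationary phase then separates the enantiomers; the (S)-enantiomer is 10, where the route is rejoined, and the (R)-enantiomer F6 is set aside.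

3. Step 14. Over-reduction (saturation of the flavone C2=C3 bond or hydrogenolytic opening of the benzylic C2–O1 bond of the flavanone) may compete with removal of the last, hindered benzyl ether. Fallback: Lewis-acid debenzylation replaces hydrogenolysis. Setting out from 28, BCl3 with pentamethylbenzene as benzyl-cation scavenger (CH2Cl2, −78 °C, MeOH quench) should cleave the four benzyl ethers while the non-chelated 7-methoxy group survives at this temperature, giving 29 directly; no new compound is made (F0).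

**Further compounds**
F1 | step 11 | (S)-5-(benzyloxy)-2-[4-(benzyloxy)-3-chlorophenyl]-7-methoxychroman-4-one | COc1cc(OCc2ccccc2)c2c(c1)O[C@H](c1ccc(OCc3ccccc3)c(Cl)c1)CC2=O
F2 | step 11 | 5,7-bis(benzyloxy)-2-[4-(benzyloxy)phenyl]-8-(4,4,5,5-tetramethyl-1,3,2-dioxaborolan-2-yl)-4H-chromen-4-one | CC1(C)OB(c2c(OCc3ccccc3)cc(OCc3ccccc3)c3c(=O)cc(-c4ccc(OCc5ccccc5)cc4)oc23)OC1(C)C
F3 | step 11 | (2S)-5-(benzyloxy)-2-{4-(benzyloxy)-3-[5,7-bis(benzyloxy)-2-(4-benzyloxyphenyl)-4-oxo-4H-chromen-8-yl]phenyl}-7-methoxychroman-4-one | COc1cc(OCc2ccccc2)c2c(c1)O[C@H](c1ccc(OCc3ccccc3)c(-c3c(OCc4ccccc4)cc(OCc4ccccc4)c4c(=O)cc(-c5ccc(OCc6ccccc6)cc5)oc34)c1)CC2=O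
F4 | step 3 | racemic 5-(benzyloxy)-4-[(tert-butyldimethylsilyl)oxy]-7-methoxy-2-[(triisopropylsilyl)ethynyl]-2H-chromene | COc1cc(OCc2ccccc2)c2c(c1)OC(C#C[Si](C(C)C)(C(C)C)C(C)C)C=C2O[Si](C)(C)C(C)(C)C
F5 | step 3 | racemic 5-(benzyloxy)-7-methoxy-2-[(triisopropylsilyl)ethynyl]chroman-4-one | COc1cc(OCc2ccccc2)c2c(c1)OC(C#C[Si](C(C)C)(C(C)C)C(C)C)CC2=O
F6 | step 3 | (R)-5-(benzyloxy)-7-methoxy-2-[(triisopropylsilyl)ethynyl]chroman-4-one | COc1cc(OCc2ccccc2)c2c(c1)O[C@@H](C#C[Si](C(C)C)(C(C)C)C(C)C)CC2=O
F0 | step 14 | none | none
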